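**Retrosynthetic overview**

1. The oxirane is introduced last, by peripheral epoxidation of the only electron-rich alkene (C4=C5) of macrocycle 18; the C8 methacrylate, C9 acetate and C11 methylene are installed just before.
2. The ten-membered carbocycle is closed at C9–C10 by a ring-closing Morita–Baylis–Hillman reaction of enoate–aldehyde 11, which also sets C9 (new method).
3. The γ-lactone and C6 come from a Nozaki–Hiyama–Kishi coupling of vinyl iodide 4 with aldehyde 8, followed by lactonisation.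
4. C7 and C8, the first stereocentres, come from a D-proline-catalysed cross-aldol of methyl 4-oxobutanoate with 2,2-dimethoxyacetaldehyde.
5. Ring order: γ-lactone, then ten-membered carbocycle, then oxirane.

Assumption: macrocycles carry germacrane numbering (C1–C15) and the target is the (4R,5R,6S,7R,8S,9S) isomer with a ring-cis C1=C10 bond (E by CIP); the CIP letters at C6 and C7 change along the route only because substituent priorities change, and no centre is inverted.

**Route**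

Step 1
Reactants: 1 pent-4-yn-1-ol
Product: 2 (E)-5-iodo-4-methylpent-4-en-1-ol
Conditions: Me3Al (3 equiv), Cp2ZrCl2 (25 mol%), CH2Cl2, 0 to 25 °C; then I2, THF, −30 °C
Reagents that add atoms: trimethylaluminium, C[Al](C)C; iodine, II
Why: Zirconium-catalysed Negishi carboalumination adds methyl and aluminium syn across the terminal alkyne with methyl on the internal carbon, and iodinolysis of the C–Al bond with retention gives only the E vinyl iodide.

Step 2
Reactants: 2 (E)-5-iodo-4-methylpent-4-en-1-ol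
Product: 4 methyl (2E,6E)-7-iodo-6-methylhepta-2,6-dienoate, via (E)-5-iodo-4-methylpent-4-enal 3 (not isolated)
Conditions: 2-iodoxybenzoic acid, Ph3P=CHCO2Me, DMSO, 25 °C
Reagents that add atoms: methyl (triphenylphosphoranylidene)acetate, COC(=O)C=P(c1ccccc1)(c1ccccc1)c1ccccc1
Why: 2-Iodoxybenzoic acid oxidises the primary alcohol to aldehyde 3 in the presence of the stabilised ylide, which traps it in an E-selective Wittig olefination.

Step 3
Reactants: 5 methyl 4-oxobutanoate; 6 2,2-dimethoxyacetaldehyde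
Product: 7 methyl (3R,4S)-3-formyl-4-hydroxy-5,5-dimethoxypentanoate
Conditions: D-proline (20 mol%), 6 (60 wt% aq., 3 equiv), DMF, 4 °C, slow addition of 5
Reagents that add atoms: none
Why: Proline-catalysed direct cross-aldol reaction in which the E-enamine of 5 adds through the hydrogen-bonded List–Houk chair to one face of the non-enolisable aldehyde 6, so the first two stereocentres (3R,4S, anti; later C7 and C8) are set together by the catalyst.

Step 4
Reactants: 7 methyl (3R,4S)-3-formyl-4-hydroxy-5,5-dimethoxypentanoate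
Product: 8 methyl (3R,4S)-4-[(tert-butyldimethylsilyl)oxy]-3-formyl-5,5-dimethoxypentanoate
Conditions: TBSOTf, 2,6-lutidine, CH2Cl2, −78 °C
Reagents that add atoms: tert-butyldimethylsilyl trifluoromethanesulfonate, CC(C)(C)[Si](C)(C)OS(=O)(=O)C(F)(F)F
Why: Low-temperature silylation caps the β-hydroxyl before retro-aldol or lactonisation can occur and supplies the non-chelating β-silyloxy group that step 5 needs.

Step 5
Reactants: 8 methyl (3R,4S)-4-[(tert-butyldimethylsilyl)oxy]-3-formyl-5,5-dimethoxypentanoate; 4 methyl (2E,6E)-7-iodo-6-methylhepta-2,6-dienoate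
Product: 10 methyl (2E,6E)-7-[(2R,3S)-3-[(1S)-1-[(tert-butyldimethylsilyl)oxy]-2,2-dimethoxyethyl]-5-oxooxolan-2-yl]-6-methylhepta-2,6-dienoate, via acyclic hydroxy diester 9 (not isolated)
Conditions: CrCl2 (4 equiv), NiCl2 (2 mol%), DMSO, 25 °C; aq. work-up; DBU (0.2 equiv), CH2Cl2, 25 °C
Reagents that add atoms: none
Why: Nozaki–Hiyama–Kishi coupling tolerates both esters and the acetal, the alkenylchromium species adds in the Felkin–Anh sense reinforced by 1,3-anti induction from the β-silyloxy group to set C6 (8R in 9), and the new γ-hydroxyl then closes the trans-disubstituted γ-lactone on the methyl ester.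

Step 6
Reactants: 10 methyl (2E,6E)-7-[(2R,3S)-3-[(1S)-1-[(tert-butyldimethylsilyl)oxy]-2,2-dimethoxyethyl]-5-oxooxolan-2-yl]-6-methylhepta-2,6-dienoate
Product: 11 methyl (2E,6E)-7-[(2R,3S)-3-[(1S)-1-[(tert-butyldimethylsilyl)oxy]-2-oxoethyl]-5-oxooxolan-2-yl]-6-methylhepta-2,6-dienoate
Conditions: TESOTf, 2,4,6-collidine, CH2Cl2, 0 °C; then H2O
Reagents that add atoms: water, O
Why: Silyl triflate/collidine acetal cleavage passes through a collidinium salt that water hydrolyses under neutral conditions, so the silyl ether, the lactone and the epimerisable α-silyloxy aldehyde centre are untouched.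

Step 7
Reactants: 11 methyl (2E,6E)-7-[(2R,3S)-3-[(1S)-1-[(tert-butyldimethylsilyl)oxy]-2-oxoethyl]-5-oxooxolan-2-yl]-6-methylhepta-2,6-dienoate
Product: 12 methyl (1(10)E,4E,6R,7S,8S,9S)-8-[(tert-butyldimethylsilyl)oxy]-9-hydroxygermacra-1(10),4-dien-12,6-olid-14-oate
Conditions: PMe3 (0.5 equiv), PhOH (1 equiv), THF/t-AmOH (4:1), 1 mM, 40 °C, 11 added by syringe pump over 12 h
Reagents that add atoms: none
Why: Proposed new method: PMe3 adds reversibly to C1 of the E-enoate, the phosphonium enolate carbon C10 attacks the tethered C9 aldehyde, phenol shuttles the proton and E1cB loss of PMe3 restores C1=C10 with C2 and C9 cis (the more stable, ring-cis geometry), the chain being pre-organised by the E-alkene and the trans-lactone, and C9 (S) is expected because the aldolate oxygen points to the ring periphery while the C8–OSi bond lies anti to the forming bond; the closest known reaction is the phosphine-mediated intramolecular Morita–Baylis–Hillman cyclisation of enoate–aldehydes, established for five- and six-membered rings but not for a ten-membered carbocycle.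

Step 8
Reactants: 12 methyl (1(10)E,4E,6R,7S,8S,9S)-8-[(tert-butyldimethylsilyl)oxy]-9-hydroxygermacra-1(10),4-dien-12,6-olid-14-oate
Product: 15 methyl (1(10)E,4E,6R,7S,8S,9S)-8-[(tert-butyldimethylsilyl)oxy]-9-hydroxygermacra-1(10),4,11(13)-trien-12,6-olid-14-oate, via C11-dimethylaminomethyl lactone 13 (not isolated), via trimethylammonium iodide 14 (not isolated)
Conditions: LiN(SiMe3)2 (2.3 equiv), THF, −78 °C; [CH2=NMe2]I, −78 to 0 °C; AcOH (1.1 equiv), then MeI, 25 °C; aq. NaHCO3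
Reagents that add atoms: N,N-dimethylmethyleneiminium iodide (Eschenmoser's salt), C=[N+](C)C.[I-]; iodomethane, CI (its methyl stays only in 14 and leaves as trimethylamine)
Why: With the alcohol carried as its alkoxide and the enoate trisubstituted, the lactone α-CH2 is the most acidic site, its enolate undergoes a Mannich reaction with the iminium salt, and quaternisation followed by base-induced elimination of trimethylamine gives the exocyclic methylene.

Step 9
Reactants: 15 methyl (1(10)E,4E,6R,7S,8S,9S)-8-[(tert-butyldimethylsilyl)oxy]-9-hydroxygermacra-1(10),4,11(13)-trien-12,6-olid-14-oate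
Product: 17 methyl (1(10)E,4E,6R,7R,8S,9S)-9-acetoxy-8-hydroxygermacra-1(10),4,11(13)-trien-12,6-olid-14-oate, via 9-O-acetyl silyl ether 16 (not isolated)
Conditions: Ac2O, DMAP (cat.), pyridine, CH2Cl2, 0 °C; MeOH quench; then HF·pyridine, THF, 0 to 25 °C
Reagents that add atoms: acetic anhydride, CC(=O)OC(C)=O
Why: DMAP-catalysed acetylation of the only free hydroxyl (C9) is followed by fluoride cleavage of the silyl ether in an acidic buffer, which does not promote acetyl migration from O9 to O8.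

Step 10
Reactants: 17 methyl (1(10)E,4E,6R,7R,8S,9S)-9-acetoxy-8-hydroxygermacra-1(10),4,11(13)-trien-12,6-olid-14-oate
Product: 18 methyl (1(10)E,4E,6R,7S,8S,9S)-9-acetoxy-8-(methacryloyloxy)germacra-1(10),4,11(13)-trien-12,6-olid-14-oate
Conditions: methacrylic anhydride, Et3N, DMAP (0.2 equiv), CH2Cl2, 0 °C
Reagents that add atoms: methacrylic anhydride, C=C(C)C(=O)OC(=O)C(C)=C
Why: DMAP-catalysed acylation of the remaining secondary alcohol is faster than acetyl migration and brings in the methacrylate only after all phosphine and strong-base steps.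

Step 11
Reactants: 18 methyl (1(10)E,4E,6R,7S,8S,9S)-9-acetoxy-8-(methacryloyloxy)germacra-1(10),4,11(13)-trien-12,6-olid-14-oate
Product: 19 methyl (1(10)E,4R,5R,6S,7R,8S,9S)-9-acetoxy-4,5-epoxy-8-(methacryloyloxy)germacra-1(10),11(13)-dien-12,6-olid-14-oate (CNP0153978.3)
Conditions: mCPBA (1.2 equiv), NaHCO3, CH2Cl2, 0 °C
Reagents that add atoms: 3-chloroperbenzoic acid, O=C(OO)c1cccc(Cl)c1
Why: Prilezhaev epoxidation in which only C4=C5 is electron-rich, and with H6 eclipsing the alkene plane (minimal allylic 1,3-strain) the peracid attacks the outer face of the E-cyclodecene on the side of O6, which gives the 4R,5R oxirane.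

**Compound list**

1 | pent-4-yn-1-ol | C#CCCCO | starting material
2 | (E)-5-iodo-4-methylpent-4-en-1-ol | I/C=C(\C)CCCO | intermediate
3 | (E)-5-iodo-4-methylpent-4-enal | I/C=C(\C)CCC=O | intermediate (not isolated)
4 | methyl (2E,6E)-7-iodo-6-methylhepta-2,6-dienoate | I/C=C(\C)CC/C=C/C(=O)OC | intermediate
5 | methyl 4-oxobutanoate | COC(=O)CCC=O | starting material
6 | 2,2-dimethoxyacetaldehyde | COC(OC)C=O | starting material
7 | methyl (3R,4S)-3-formyl-4-hydroxy-5,5-dimethoxypentanoate | COC(=O)C[C@@H](C=O)[C@H](O)C(OC)OC | intermediate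
8 | methyl (3R,4S)-4-[(tert-butyldimethylsilyl)oxy]-3-formyl-5,5-dimethoxypentanoate | COC(=O)C[C@@H](C=O)[C@H](O[Si](C)(C)C(C)(C)C)C(OC)OC | intermediate
9 | dimethyl (2E,6E,8R,9S)-9-[(1S)-1-[(tert-butyldimethylsilyl)oxy]-2,2-dimethoxyethyl]-8-hydroxy-6-methylundeca-2,6-dienedioate | COC(=O)C[C@@H]([C@H](O)/C=C(\C)CC/C=C/C(=O)OC)[C@H](O[Si](C)(C)C(C)(C)C)C(OC)OC | intermediate (not isolated)
10 | methyl (2E,6E)-7-[(2R,3S)-3-[(1S)-1-[(tert-butyldimethylsilyl)oxy]-2,2-dimethoxyethyl]-5-oxooxolan-2-yl]-6-methylhepta-2,6-dienoate | O=C1C[C@H]([C@H](O[Si](C)(C)C(C)(C)C)C(OC)OC)[C@@H](/C=C(\C)CC/C=C/C(=O)OC)O1 | intermediate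
11 | methyl (2E,6E)-7-[(2R,3S)-3-[(1S)-1-[(tert-butyldimethylsilyl)oxy]-2-oxoethyl]-5-oxooxolan-2-yl]-6-methylhepta-2,6-dienoate | O=C1C[C@H]([C@H](O[Si](C)(C)C(C)(C)C)C=O)[C@@H](/C=C(\C)CC/C=C/C(=O)OC)O1 | intermediate
12 | methyl (1(10)E,4E,6R,7S,8S,9S)-8-[(tert-butyldimethylsilyl)oxy]-9-hydroxygermacra-1(10),4-dien-12,6-olid-14-oate (ten-membered carbocycle trans-fused to the γ-lactone) | CC(C)(C)[Si](C)(C)O[C@H]1[C@H]2CC(=O)O[C@@H]2/C=C(\C)CC/C=C(/C(=O)OC)[C@@H]1O | intermediate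
13 | methyl (1(10)E,4E,6R,7S,8S,9S)-8-[(tert-butyldimethylsilyl)oxy]-11-[(dimethylamino)methyl]-9-hydroxygermacra-1(10),4-dien-12,6-olid-14-oate (C11 epimers) | CC(C)(C)[Si](C)(C)O[C@H]1[C@H]2C(CN(C)C)C(=O)O[C@@H]2/C=C(\C)CC/C=C(/C(=O)OC)[C@@H]1O | intermediate (not isolated)
14 | N-methyl quaternary ammonium iodide of 13 (C11 epimers) | CC(C)(C)[Si](C)(C)O[C@H]1[C@H]2C(C[N+](C)(C)C)C(=O)O[C@@H]2/C=C(\C)CC/C=C(/C(=O)OC)[C@@H]1O.[I-] | intermediate (not isolated)
15 | methyl (1(10)E,4E,6R,7S,8S,9S)-8-[(tert-butyldimethylsilyl)oxy]-9-hydroxygermacra-1(10),4,11(13)-trien-12,6-olid-14-oate | CC(C)(C)[Si](C)(C)O[C@H]1[C@H]2C(=C)C(=O)O[C@@H]2/C=C(\C)CC/C=C(/C(=O)OC)[C@@H]1O | intermediate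
16 | methyl (1(10)E,4E,6R,7S,8S,9S)-9-acetoxy-8-[(tert-butyldimethylsilyl)oxy]germacra-1(10),4,11(13)-trien-12,6-olid-14-oate | CC(C)(C)[Si](C)(C)O[C@H]1[C@H]2C(=C)C(=O)O[C@@H]2/C=C(\C)CC/C=C(/C(=O)OC)[C@@H]1OC(C)=O | intermediate (not isolated)
17 | methyl (1(10)E,4E,6R,7R,8S,9S)-9-acetoxy-8-hydroxygermacra-1(10),4,11(13)-trien-12,6-olid-14-oate | O[C@H]1[C@H]2C(=C)C(=O)O[C@@H]2/C=C(\C)CC/C=C(/C(=O)OC)[C@@H]1OC(C)=O | intermediate
18 | methyl (1(10)E,4E,6R,7S,8S,9S)-9-acetoxy-8-(methacryloyloxy)germacra-1(10),4,11(13)-trien-12,6-olid-14-oate | C=C(C)C(=O)O[C@H]1[C@H]2C(=C)C(=O)O[C@@H]2/C=C(\C)CC/C=C(/C(=O)OC)[C@@H]1OC(C)=O | intermediate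
19 | methyl (1(10)E,4R,5R,6S,7R,8S,9S)-9-acetoxy-4,5-epoxy-8-(methacryloyloxy)germacra-1(10),11(13)-dien-12,6-olid-14-oate (CNP0153978.3) | C=C(C)C(=O)O[C@H]1[C@H]2C(=C)C(=O)O[C@@H]2[C@H]2O[C@]2(C)CC/C=C(/C(=O)OC)[C@@H]1OC(C)=O | target

**Step count and risk**

Total steps: 11. Longest linear sequence: 9 (steps 3 to 11 from 5 and 6; equally steps 1, 2 and 5 to 11 from 1).

The three steps most likely to fail:

Step 7 (the new ring-closing Morita–Baylis–Hillman reaction). The ten-membered closure may lose to oligomerisation, to epimerisation of the α-silyloxy aldehyde, or give the wrong C9 epimer. The fallback uses known chemistry, a Nozaki–Hiyama–Kishi macrocyclisation, and sets out from 8 and 2. Coupling 8 with the free alcohol 2 (CrCl2, NiCl2 cat., DMSO) gives methyl (3S,4R,5E)-3-[(1S)-1-[(tert-butyldimethylsilyl)oxy]-2,2-dimethoxyethyl]-4,9-dihydroxy-6-methylnon-5-enoate F1, which lactonises (DBU cat.) to (4S,5R)-4-[(1S)-1-[(tert-butyldimethylsilyl)oxy]-2,2-dimethoxyethyl]-5-[(1E)-5-hydroxy-2-methylpent-1-en-1-yl]oxolan-2-one F2. Dess–Martin oxidation gives the aldehyde (4E)-5-[(2R,3S)-3-[(1S)-1-[(tert-butyldimethylsilyl)oxy]-2,2-dimethoxyethyl]-5-oxooxolan-2-yl]-4-methylpent-4-enal F3. A Wittig reaction with the iodo-ylide made in the flask from Ph3P=CHCO2Me, N-iodosuccinimide and K2CO3 gives the Z α-iodoenoate methyl (2Z,6E)-2-iodo-7-[(2R,3S)-3-[(1S)-1-[(tert-butyldimethylsilyl)oxy]-2,2-dimethoxyethyl]-5-oxooxolan-2-yl]-6-methylhepta-2,6-dienoate F4. Acetal cleavage as in step 6 gives the iodo-enoate aldehyde methyl (2Z,6E)-2-iodo-7-[(2R,3S)-3-[(1S)-1-[(tert-butyldimethylsilyl)oxy]-2-oxoethyl]-5-oxooxolan-2-yl]-6-methylhepta-2,6-dienoate F5. Ring closure with CrCl2 and NiCl2 (cat.) in DMSO/THF at 2 mM then forms the C9–C10 bond with retention of the alkene geometry, and the route is rejoined at 12.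

Step 5 (configuration at C6). The Felkin selectivity of the chromium reagent may be only moderate. The fallback replaces substrate-controlled addition by a hydroxyl-directed reduction and sets out from 7 and 4. Coupling of the unprotected aldol 7 with 4 (CrCl2, NiCl2 cat., DMSO, 0 °C, neutral work-up) gives dimethyl (2E,6E,9S)-8-hydroxy-9-[(1S)-1-hydroxy-2,2-dimethoxyethyl]-6-methylundeca-2,6-dienedioate F6 as a C8 epimer mixture. MnO2 oxidises only the allylic alcohol to the enone dimethyl (2E,6E,9R)-9-[(1S)-1-hydroxy-2,2-dimethoxyethyl]-6-methyl-8-oxoundeca-2,6-dienedioate F7. Evans–Saksena reduction (Me4NBH(OAc)3, MeCN/AcOH, −30 °C) delivers hydride intramolecularly from the C8-bound borate and gives the 1,3-anti diol dimethyl (2E,6E,8R,9S)-8-hydroxy-9-[(1S)-1-hydroxy-2,2-dimethoxyethyl]-6-methylundeca-2,6-dienedioate F8. DBU-catalysed lactonisation to the more stable trans γ-lactone gives methyl (2E,6E)-7-[(2R,3R)-3-[(1S)-1-hydroxy-2,2-dimethoxyethyl]-5-oxooxolan-2-yl]-6-methylhepta-2,6-dienoate F9, and silylation (TBSOTf, 2,6-lutidine) rejoins the route at 10.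

Step 8 (lactone enolate chemistry on the macrocycle). The dianion may undergo silyl migration from O8 to O9 or transannular Michael addition of the lactone enolate to C1. The fallback moves the enolate step to the acyclic, hydroxyl-free stage and sets out from 10. Treatment of 10 with LiN(SiMe3)2 (1.05 equiv, THF, −78 °C) and [CH2=NMe2]I gives the Mannich base methyl (2E,6E)-7-[(2R,3S)-3-[(1S)-1-[(tert-butyldimethylsilyl)oxy]-2,2-dimethoxyethyl]-4-[(dimethylamino)methyl]-5-oxooxolan-2-yl]-6-methylhepta-2,6-dienoate F10. Acetal cleavage as in step 6 gives the aldehyde methyl (2E,6E)-7-[(2R,3S)-3-[(1S)-1-[(tert-butyldimethylsilyl)oxy]-2-oxoethyl]-4-[(dimethylamino)methyl]-5-oxooxolan-2-yl]-6-methylhepta-2,6-dienoate F11, in which the amine masks the future methylene from the phosphine. Ring closure as in step 7 gives 13, and quaternisation with MeI followed by aq. NaHCO3 rejoins the route at 15.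

**Further compounds**

F1 | step 7 | methyl (3S,4R,5E)-3-[(1S)-1-[(tert-butyldimethylsilyl)oxy]-2,2-dimethoxyethyl]-4,9-dihydroxy-6-methylnon-5-enoate | COC(=O)C[C@@H]([C@H](O)/C=C(\C)CCCO)[C@H](O[Si](C)(C)C(C)(C)C)C(OC)OC
F2 | step 7 | (4S,5R)-4-[(1S)-1-[(tert-butyldimethylsilyl)oxy]-2,2-dimethoxyethyl]-5-[(1E)-5-hydroxy-2-methylpent-1-en-1-yl]oxolan-2-one | O=C1C[C@H]([C@H](O[Si](C)(C)C(C)(C)C)C(OC)OC)[C@@H](/C=C(\C)CCCO)O1
F3 | step 7 | (4E)-5-[(2R,3S)-3-[(1S)-1-[(tert-butyldimethylsilyl)oxy]-2,2-dimethoxyethyl]-5-oxooxolan-2-yl]-4-methylpent-4-enal | O=C1C[C@H]([C@H](O[Si](C)(C)C(C)(C)C)C(OC)OC)[C@@H](/C=C(\C)CCC=O)O1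
F4 | step 7 | methyl (2Z,6E)-2-iodo-7-[(2R,3S)-3-[(1S)-1-[(tert-butyldimethylsilyl)oxy]-2,2-dimethoxyethyl]-5-oxooxolan-2-yl]-6-methylhepta-2,6-dienoate | O=C1C[C@H]([C@H](O[Si](C)(C)C(C)(C)C)C(OC)OC)[C@@H](/C=C(\C)CC/C=C(/C(=O)OC)I)O1
F5 | step 7 | methyl (2Z,6E)-2-iodo-7-[(2R,3S)-3-[(1S)-1-[(tert-butyldimethylsilyl)oxy]-2-oxoethyl]-5-oxooxolan-2-yl]-6-methylhepta-2,6-dienoate | O=C1C[C@H]([C@H](O[Si](C)(C)C(C)(C)C)C=O)[C@@H](/C=C(\C)CC/C=C(/C(=O)OC)I)O1
F6 | step 5 | dimethyl (2E,6E,9S)-8-hydroxy-9-[(1S)-1-hydroxy-2,2-dimethoxyethyl]-6-methylundeca-2,6-dienedioate (C8 epimers) | COC(=O)C[C@@H](C(O)/C=C(\C)CC/C=C/C(=O)OC)[C@H](O)C(OC)OC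
F7 | step 5 | dimethyl (2E,6E,9R)-9-[(1S)-1-hydroxy-2,2-dimethoxyethyl]-6-methyl-8-oxoundeca-2,6-dienedioate | COC(=O)C[C@@H](C(=O)/C=C(\C)CC/C=C/C(=O)OC)[C@H](O)C(OC)OC
F8 | step 5 | dimethyl (2E,6E,8R,9S)-8-hydroxy-9-[(1S)-1-hydroxy-2,2-dimethoxyethyl]-6-methylundeca-2,6-dienedioate | COC(=O)C[C@@H]([C@H](O)/C=C(\C)CC/C=C/C(=O)OC)[C@H](O)C(OC)OC
F9 | step 5 | methyl (2E,6E)-7-[(2R,3R)-3-[(1S)-1-hydroxy-2,2-dimethoxyethyl]-5-oxooxolan-2-yl]-6-methylhepta-2,6-dienoate | O=C1C[C@H]([C@H](O)C(OC)OC)[C@@H](/C=C(\C)CC/C=C/C(=O)OC)O1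
F10 | step 8 | methyl (2E,6E)-7-[(2R,3S)-3-[(1S)-1-[(tert-butyldimethylsilyl)oxy]-2,2-dimethoxyethyl]-4-[(dimethylamino)methyl]-5-oxooxolan-2-yl]-6-methylhepta-2,6-dienoate (C4 epimers of the oxolane) | O=C1C(CN(C)C)[C@H]([C@H](O[Si](C)(C)C(C)(C)C)C(OC)OC)[C@@H](/C=C(\C)CC/C=C/C(=O)OC)O1
F11 | step 8 | methyl (2E,6E)-7-[(2R,3S)-3-[(1S)-1-[(tert-butyldimethylsilyl)oxy]-2-oxoethyl]-4-[(dimethylamino)methyl]-5-oxooxolan-2-yl]-6-methylhepta-2,6-dienoate (C4 epimers of the oxolane) | O=C1C(CN(C)C)[C@H]([C@H](O[Si](C)(C)C(C)(C)C)C=O)[C@@H](/C=C(\C)CC/C=C/C(=O)OC)O1
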